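**Retrosynthetic overview**
- Target ⇐ one-pot BCl3 unmasking (5-OMe by carbonyl chelation, two benzyl ethers) of 2-[2,4-bis(benzyloxy)phenyl]-3,5,6,7,8-pentamethoxychromone.
- Pyranone ring (the only ring made, closed last) ⇐ O1–C8a bond, by dehydrogenative coupling of a diketone oxygen with the one free aryl C–H of an acyclic 2-methoxy-1,3-diaryl-1,3-dione.
- 1,3-Dione ⇐ C-acylation of the enolate of 2-methoxy-1-(2,3,4,5-tetramethoxyphenyl)ethanone with 2,4-bis(benzyloxy)benzoyl chloride.
- α-Methoxy ketone ⇐ ortho-lithiation of 1,2,3,4-tetramethoxybenzene plus the Weinreb amide of methoxyacetic acid; rings A and B are bought as arenes.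

Assumption: the target has no stereocentre and is achiral, so no enantiomer has to be set; the only stereocentre on the way (C2 of dione 8) is racemic, enolisable and removed in step 3.

**Step 1**
Reactants: 1 1,2,3,4-tetramethoxybenzene; 2 N,2-dimethoxy-N-methylacetamide
Product: 4 2-methoxy-1-(2,3,4,5-tetramethoxyphenyl)ethan-1-one, via (2,3,4,5-tetramethoxyphenyl)lithium 3 (not isolated)
Conditions: n-BuLi (1.1 equiv), TMEDA (1.1 equiv), THF, 0 °C, 1 h; then 2, −78 → 0 °C; 1 M HCl
Reagents that add atoms: none
Why: Methoxy-directed ortho-metalation of the symmetric arene gives a single aryllithium, and its addition to the Weinreb amide stops at the chelated tetrahedral adduct, so the α-methoxy ketone forms without over-addition (directed ortho-metalation / Weinreb ketone synthesis).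

**Step 2**
Reactants: 4 2-methoxy-1-(2,3,4,5-tetramethoxyphenyl)ethan-1-one; 5 2,4-bis(benzyloxy)benzoic acid
Product: 8 1-[2,4-bis(benzyloxy)phenyl]-2-methoxy-3-(2,3,4,5-tetramethoxyphenyl)propane-1,3-dione (racemic), via 2,4-bis(benzyloxy)benzoyl chloride 6 (not isolated), via lithium (Z)-2-methoxy-1-(2,3,4,5-tetramethoxyphenyl)ethen-1-olate 7 (not isolated)
Conditions: 5, (COCl)2, cat. DMF, CH2Cl2, 0 °C → rt, evaporate; 4 (2.0 equiv, excess recovered), LiHMDS (2.1 equiv), THF/toluene, −78 °C; add 6 (1.0 equiv), −78 → 0 °C; 1 M HCl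
Reagents that add atoms: none
Why: Crossed Claisen-type C-acylation of a chelated lithium enolate with an aroyl chloride, in which the second equivalent of enolate deprotonates the more acidic 1,3-diketone and so prevents double acylation; the new methine centre is racemic and is destroyed in step 3.

**Step 3**
Reactants: 8 1-[2,4-bis(benzyloxy)phenyl]-2-methoxy-3-(2,3,4,5-tetramethoxyphenyl)propane-1,3-dione
Product: 9 2-[2,4-bis(benzyloxy)phenyl]-3,5,6,7,8-pentamethoxy-4H-chromen-4-one
Conditions: graphite(+)/Pt(−), undivided cell, constant current (4 mA cm−2, 2.2 F mol−1), (2,4-Br2C6H3)3N (10 mol %), n-Bu4NBF4 (0.1 M), CH2Cl2/HFIP 4:1, 0 °C, Ar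
Reagents that add atoms: none
Why: Proposed new method: mediated anodic dehydrogenative ring closure between a diketone oxygen and an aryl C–H. The triarylaminium mediator (about +1.5 V vs SCE) oxidises only the tetramethoxyaryl ring to its radical cation, because the acyl-substituted resorcinol diether ring and the benzyl groups lie higher. The oxygen of the neighbouring aroyl carbonyl then adds through a six-membered transition state to C6, the only unsubstituted ring carbon, which is ortho to the coplanar 5-OMe and para to the 3-OMe. Loss of the methine proton, a second electron and the aryl proton gives the aromatic chromone, while HFIP is reduced to H2 at the cathode; HFIP also keeps the substrate in its neutral keto/enol form, so the methine is not oxidised as an enolate. The closest known reaction type is the oxidative (FeCl3, DDQ or anodic) enol or carboxyl O–H/aryl C–H cyclisation of electron-rich arenes to benzofurans, coumestans and benzocoumarins, which has not been used to close a 4-pyranone from a 1,3-diketone.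

**Step 4**
Reactants: 9 2-[2,4-bis(benzyloxy)phenyl]-3,5,6,7,8-pentamethoxy-4H-chromen-4-one
Product: 10 2-(2,4-dihydroxyphenyl)-5-hydroxy-3,6,7,8-tetramethoxy-4H-chromen-4-one (5,2',4'-trihydroxy-3,6,7,8-tetramethoxyflavone)
Conditions: BCl3 (6 equiv), C6HMe5 (6 equiv), CH2Cl2, −78 → 0 °C; MeOH, then aq. NaHCO3
Reagents that add atoms: none
Why: Chelation-controlled demethylation (BCl3 bound to the C4 carbonyl cleaves only the peri 5-OMe) runs together with Lewis-acid debenzylation with pentamethylbenzene as cation scavenger; the unchelated 6-, 7- and 8-OMe stay, as does the 3-OMe once the carbonyl is tied up in the 5-O–B chelate.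

**Compound list**
1 | 1,2,3,4-tetramethoxybenzene | COc1ccc(OC)c(OC)c1OC | starting material
2 | N,2-dimethoxy-N-methylacetamide | COCC(=O)N(C)OC | starting material
3 | (2,3,4,5-tetramethoxyphenyl)lithium | [Li]c1cc(OC)c(OC)c(OC)c1OC | intermediate
4 | 2-methoxy-1-(2,3,4,5-tetramethoxyphenyl)ethan-1-one | COCC(=O)c1cc(OC)c(OC)c(OC)c1OC | intermediate
5 | 2,4-bis(benzyloxy)benzoic acid | OC(=O)c1ccc(OCc2ccccc2)cc1OCc1ccccc1 | starting material
6 | 2,4-bis(benzyloxy)benzoyl chloride | O=C(Cl)c1ccc(OCc2ccccc2)cc1OCc1ccccc1 | intermediate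
7 | lithium (Z)-2-methoxy-1-(2,3,4,5-tetramethoxyphenyl)ethen-1-olate | [Li+].[O-]/C(=C\OC)c1cc(OC)c(OC)c(OC)c1OC | intermediate
8 | 1-[2,4-bis(benzyloxy)phenyl]-2-methoxy-3-(2,3,4,5-tetramethoxyphenyl)propane-1,3-dione (racemic, labile centre) | COC(C(=O)c1ccc(OCc2ccccc2)cc1OCc1ccccc1)C(=O)c1cc(OC)c(OC)c(OC)c1OC | intermediate
9 | 2-[2,4-bis(benzyloxy)phenyl]-3,5,6,7,8-pentamethoxy-4H-chromen-4-one | COc1c(-c2ccc(OCc3ccccc3)cc2OCc2ccccc2)oc2c(OC)c(OC)c(OC)c(OC)c2c1=O | intermediate
10 | 2-(2,4-dihydroxyphenyl)-5-hydroxy-3,6,7,8-tetramethoxy-4H-chromen-4-one (achiral) | COc1c(OC)c(O)c2c(=O)c(OC)c(-c3ccc(O)cc3O)oc2c1OC | target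

**Step count**
Total: 4 steps. The activation of 5 to 6 and the enolate formation are telescoped into step 2.
Longest linear sequence: 4 steps (1 → 4 → 8 → 9 → 10).

**Steps most likely to fail**

Step 3 (the new ring closure). The carbonyl oxygen may add ipso at the methoxy-bearing C2 of the radical cation instead of at C6–H, which would lead to quinone-ketal or 6,7,8-trimethoxy products. The methine may be oxidised, or product 9 over-oxidised to a 5,8-quinone. The fallback uses known chemistry, sets out from ketone 4 and comes back at chromone 9. Ring bromination of 4 at its only free position (NBS, MeCN, 0 °C → rt) gives 1-(2-bromo-3,4,5,6-tetramethoxyphenyl)-2-methoxyethan-1-one F1. Its lithium enolate is C-acylated with acid chloride 6 under the step 2 conditions to give 1-[2,4-bis(benzyloxy)phenyl]-3-(2-bromo-3,4,5,6-tetramethoxyphenyl)-2-methoxypropane-1,3-dione F2. Intramolecular Ullmann-type O-arylation of the diketone enolate (CuI, 1,10-phenanthroline, K2CO3, DMF, 110 °C) then closes the same O1–C8a bond and gives 9.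

Step 2 (C-acylation). The hindered ortho-benzyloxy aroyl chloride may give O-acylation, and the 2-methoxy-1,3-dione may undergo retro-Claisen cleavage. The fallback sets out from ketone 4 and comes back at dione 8. Aldol addition of enolate 7 to purchased 2,4-bis(benzyloxy)benzaldehyde (O=Cc1ccc(OCc2ccccc2)cc1OCc1ccccc1; THF, −78 °C) gives 3-[2,4-bis(benzyloxy)phenyl]-3-hydroxy-2-methoxy-1-(2,3,4,5-tetramethoxyphenyl)propan-1-one F3, a racemic diastereomer mixture in which both centres are later lost. Oxidation of this β-hydroxy ketone with IBX (EtOAc, 75 °C) gives 8.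

Step 4 (one-pot unmasking). The excess BCl3 needed for debenzylation may also cleave the 3-OMe or 6-OMe, or the benzyl cations may alkylate the resorcinol ring. The fallback sets out from chromone 9 and comes back at target 10. Hydrogenolysis (H2, 1 atm, Pd/C, EtOAc/MeOH, rt) first removes both benzyl groups to give 2-(2,4-dihydroxyphenyl)-3,5,6,7,8-pentamethoxy-4H-chromen-4-one F4. Chelation-controlled demethylation with anhydrous AlCl3 in MeCN (rt → 50 °C, then dilute HCl) then cleaves only the 5-OMe and gives 10.

**Further compounds**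
F1 | step 3 | 1-(2-bromo-3,4,5,6-tetramethoxyphenyl)-2-methoxyethan-1-one | COCC(=O)c1c(Br)c(OC)c(OC)c(OC)c1OC
F2 | step 3 | 1-[2,4-bis(benzyloxy)phenyl]-3-(2-bromo-3,4,5,6-tetramethoxyphenyl)-2-methoxypropane-1,3-dione (racemic) | COC(C(=O)c1ccc(OCc2ccccc2)cc1OCc1ccccc1)C(=O)c1c(Br)c(OC)c(OC)c(OC)c1OC
F3 | step 2 | 3-[2,4-bis(benzyloxy)phenyl]-3-hydroxy-2-methoxy-1-(2,3,4,5-tetramethoxyphenyl)propan-1-one (racemic, diastereomer mixture) | COC(C(O)c1ccc(OCc2ccccc2)cc1OCc1ccccc1)C(=O)c1cc(OC)c(OC)c(OC)c1OC
F4 | step 4 | 2-(2,4-dihydroxyphenyl)-3,5,6,7,8-pentamethoxy-4H-chromen-4-one | COc1c(-c2ccc(O)cc2O)oc2c(OC)c(OC)c(OC)c(OC)c2c1=O
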